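The readings were generated by integration with constants of no real substance.

The ratio I start from is r, the partner charged as a fraction of the substrate charged: 0.530 in oak, 0.309 in ash, 4.20 in birch.

| setting | birch | ash | oak | eta | theta | gamma | delta | epsilon | zeta |
|---|---|---|---|---|---|---|---|---|---|
| substrate | 0.0025 M | 0.034 M | 0.010 M | 0.010 M | 0.040 M | 0.0030 M | 0.0030 M | 0.0060 M | 0.0060 M |
| partner | 0.0105 M | 0.0105 M | 0.0053 M | 0.0105 M | 0.0150 M | 0.00800 M | 0.00250 M | 0.00250 M | 0.0105 M |
| temperature | 15 °C | 30 °C | 15 °C | 40 °C | 40 °C | 25 °C | 40 °C | 20 °C | 25 °C |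
| remark | run made earlier | run made earlier | run made earlier |  |  |  |  |  |  |
| time |  |  |  | 15 h | 15 h | 15 h | 15 h | 15 h | 15 h |

| run | time / h | first product / % | bis adduct / % | isomer of the product / % |
|---|---|---|---|---|
| birch | 5.00 | 28.6 | 15.0 | 1.5 |
| birch | 10.0 | 29.5 | 25.4 | 3.1 |
| birch | 15.0 | 28.6 | 34.4 | 2.4 |
| birch | 20.0 | 27.4 | 38.8 | 4.2 |
| birch | 30.0 | 25.2 | 44.7 | 4.2 |
| ash | 2.50 | 16.7 | 3.3 | 1.2 |
| ash | 5.00 | 14.6 | 3.4 | 2.9 |
| ash | 8.00 | 15.5 | 3.0 | 1.6 |
| ash | 10.0 | 14.7 | 4.0 | 3.8 |
| ash | 12.0 | 15.4 | 3.4 | 4.3 |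
| oak | 2.50 | 13.6 | 0.8 | 0 |
| oak | 6.00 | 20.3 | 4.5 | 0.9 |
| oak | 15.0 | 22.4 | 6.8 | 2.0 |
| oak | 30.0 | 22.4 | 7.3 | 3.7 |

(each reading ± 0.5 percentage points)

- the analysis behind the earlier runs scatters by 0.5 percentage points, standard deviation

- ranking by share of first product in all that became first product or bis adduct or isomer of the product, from high to low, at 15 h (eta / theta / gamma / delta / epsilon / zeta)
- the share of first product in all that became first product or bis adduct or isomer of the product of the flask you put first, at 15 h
- the share of first product in all that became first product or bis adduct or isomer of the product of the flask you put last, at 15 h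

Now I count turnovers. A substrate that became first product or isomer of the product took one partner, and a bis adduct took two. So n, the first product plus the isomer plus twice the bis adduct, as fractions of the substrate charge, is the partner placed per substrate. At the last readings n is 0.407 in oak, 0.265 in ash and 1.19 in birch. Oak has placed 0.768 of its partner, birch 0.283. My guess is that partner wasted on itself competes with partner adding to substrate, so that waste per addition grows with r. The plainest form is then 1/n = 1/r + w. Solved run by run, w is 0.570, 0.535 and 0.604, and I carry the mean, 0.570, as the waste term.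

I now tie the share, the selectivity for first product, to turnovers. Bis adduct as a fraction of all converted, divided by n, reads 0.537, 0.555 and 0.508, mean 0.533. At their last readings, birch and oak keep on average 0.858 of first product plus isomer as first product. I take the share as that fraction times (1 − 0.533 n).

My reckoning gives theta 71.6%, epsilon 70.4%, delta 59.9%, eta 55.7%, zeta 45.7% and gamma 37.3%. It carries no temperature, and 40 °C lies above ash at 30 °C.

The forecast differs from mine: it gives epsilon > zeta > theta > delta > gamma > eta, from 72% down to 31%, and says “Only epsilon is clearly separated”.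

The flasks give epsilon > theta > delta > eta > zeta > gamma, from 72.0% down to 42.0%.

    first product ⇌ isomer of the product (K = 0.180, k = 0.00368 min⁻¹, Ea = 94.0 kJ mol⁻¹, ΔH = −12.0 kJ mol⁻¹)
    partner → decomposed reagent (k = 9.32 × 10⁻⁴ min⁻¹, Ea = 98.0 kJ mol⁻¹)
    2 partner → self-condensation product (k = 1.04 L mol⁻¹ min⁻¹, Ea = 59.0 kJ mol⁻¹)
    substrate + partner → first product + by-product (k = 1.29 L mol⁻¹ min⁻¹, Ea = 46.0 kJ mol⁻¹)
    partner + first product → bis adduct + by-product (k = 2.04 L mol⁻¹ min⁻¹, Ea = 51.0 kJ mol⁻¹)
    (constants at 40 °C)

Gamma stands above my share, 42.0% against 37.3%. I reckoned n = 1.06, but at 15.0 h gamma counts 0.944, with 7.19% of its partner left, and at 150 h it counts 1.09. The neighbouring flask is gamma with 0.0075 M of substrate, so r is 1.07. The waste term gives n = 0.663 and a share of 55.4%. At 15.0 h the neighbouring flask counts 0.651 and gives a share of 53.2%, with 52.1% of its substrate left.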